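The pitfall is a double count: an idle adduct holds two units of starting material but is one target, so a share of target has to come from target made, not from units held.

    solid partner ⇌ fresh partner, rate k1*(cs1 - [fresh partner]) while solid is left; crystals form when [fresh partner] > cs1 (cs1 = 18 mM, k1 = 8.3 × 10⁻⁶ s⁻¹)
    open intermediate + second intermediate → target (k2 = 0.019 M⁻¹ s⁻¹)
    starting material ⇌ open intermediate (K3 = 2.3, k3 = 2.4 × 10⁻⁴ s⁻¹)
    2 second intermediate → homo product (k4 = 0.013 M⁻¹ s⁻¹)
    starting material + target ⇌ idle adduct, settled at all times (K5 = 520 M⁻¹)
    fresh partner → second intermediate (k6 = 3.2 × 10⁻⁶ s⁻¹)
all flasks: starting material 0.020 M; solid partner 0.0200 M
- summer: time 40 h
- dawn: time 80 h
- percent here means starting material units held: one idle adduct counts as two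
- what is said of target includes idle adduct
- for a step with 2 of a species take k times the square, and two of it per event
- solid partner is a solid; its amount is given per volume of the solution
- at the start none of the solid partner is in solution
- in an amount of target, one idle adduct counts as one target
- run time (summer): 40 h
1. which of these there is most of at the end, counted by the starting material in it, summer (target / starting material / open intermediate)
2. which of these there is most of at the end, counted by the starting material in it, dawn (target / starting material / open intermediate)
3. how much there is at the end of the one of these that leads, in percent of the starting material charged: summer
4. how much there is at the end of the one of these that leads, in percent of the starting material charged: dawn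

I compare two half-lives. Fresh partner turns into second intermediate with a half-life of 60 h. With open intermediate at its balance value of 0.0139 M, before any of it is used, second intermediate is captured with a half-life of 0.727 h. Because capture is much faster, second intermediate stays in a quasi-steady state, and target is made about as fast as fresh partner turns over.

So I write the balance of the solid partner. While solid remains, c(fresh partner) climbs towards 13.0 mM. The time integral of that rise, times the turnover constant 3.2 × 10⁻⁶ s⁻¹, gives the delivered share, the second intermediate made in percent of the charge. It is 15.3% in summer and 42.4% in dawn. The dawn figure runs slightly high, since the balance then reaches 21.0 mM, more than the charge.

Each delivered unit that ends as target takes one or two units out of the pool of starting material and open intermediate. Counting two for each gives open intermediate 48.4% in summer, more than the delivered share, so I expect it to lead there. Counting one for each gives 40.1% in dawn, less than the delivered share, so I expect target to lead there at about that share.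

The forecast gives open intermediate at 53% in summer and target at 60% in dawn, arguing: “each idle adduct ties up a second starting-material unit, the target's share grows faster than its formation alone suggests”. My dawn figure of 42.4% is lower than its.

The simulation gives open intermediate at 52.7% in summer and target at 39.3% in dawn, and my reckoned delivered share for dawn, 42.4%, is higher than that target. Dawn read at 50 h still has 21.6% of its solid partner, so the same reckoning applies there while solid is left and gives a delivered share of 21.6%. That flask holds target at 20.3% and open intermediate at 46.0%.

Its constants are assumed; the run is a simulation.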